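**Retrosynthetic overview**
- The route rests on the unsymmetrical conjugated diyne C5≡C6–C7≡C8. It lies between the C1–C4 acid arm and the fifteen methylenes C9–C23 that end at furan C2. It is treated as an ynone (C5≡C6–C8=O) into which one carbon, C7, is inserted from CBr4, so two alkynes never have to be cross-coupled.
- Disconnections:
  - CO2H ⇒ CH2OTBS.
  - C6–C7 and C7≡C8 ⇒ 1,2-shift in the lithium alkylidene carbenoid of a 1,1-dibromo-2-alkynyl olefin.
  - C7=C8 ⇒ Ramirez olefination of the ynone.
  - C6–C8 ⇒ lithium acetylide of O-silylated hex-5-yn-1-ol + 16-(furan-2-yl)hexadecanal.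
  - Furan C2–C23 ⇒ 2-furyllithium + a C16 ω-bromo ether from hexadecane-1,16-diol.
- Rings: none is formed. The furan, the only ring, is bought and is kept away from strong acid, halogen electrophiles and chromium oxidants.

Key step: step 10

Remark: the target has no stereocentre. The acetal carbon of the THP ethers and the propargylic carbinol carbon are carried as racemates, and both vanish before the key step.

**Step 1**
Reactants: 1 hexadecane-1,16-diol
Product: 2 16-bromohexadecan-1-ol
Conditions: 48% aq. HBr (1.2 equiv), toluene, reflux
Reagents that add atoms: hydrogen bromide, Br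
Why: Nucleophilic substitution of the protonated alcohol in the two-phase HBr/toluene system should stop largely at the monobromide, because the bromo alcohol moves into the toluene layer where aggregation shields its hydroxyl, and residual diol and dibromide are removed by chromatography.

**Step 2**
Reactants: 2 16-bromohexadecan-1-ol
Product: 3 2-[(16-bromohexadecyl)oxy]tetrahydro-2H-pyran (racemic)
Conditions: 3,4-dihydro-2H-pyran (1.5 equiv), PPTS (cat.), CH2Cl2, rt
Reagents that add atoms: 3,4-dihydro-2H-pyran, C1=COCCC1
Why: Acid-catalysed tetrahydropyranylation (addition of the alcohol to the enol ether) removes the hydroxyl proton, which would otherwise consume organolithium and give a poorly soluble long-chain alkoxide, and the new acetal centre is racemic and of no consequence.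

**Step 3**
Reactants: 4 furan; 3 2-[(16-bromohexadecyl)oxy]tetrahydro-2H-pyran
Product: 6 2-{[16-(furan-2-yl)hexadecyl]oxy}tetrahydro-2H-pyran (racemic), via 2-furyllithium 5 (not isolated)
Conditions: furan (2 equiv), n-BuLi (1.5 equiv), THF, −78 → 0 °C; then DMPU, 3, 0 °C → rt
Reagents that add atoms: none
Why: Furan is lithiated selectively next to the ring oxygen, and the 2-furyllithium, activated by DMPU, displaces the unhindered primary bromide in an SN2 alkylation that forms the furan C2–C23 bond while the THP acetal is inert to base.

**Step 4**
Reactants: 6 2-{[16-(furan-2-yl)hexadecyl]oxy}tetrahydro-2H-pyran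
Product: 7 16-(furan-2-yl)hexadecan-1-ol
Conditions: PPTS (cat.), MeOH/THF, 45 °C
Reagents that add atoms: none
Why: Transacetalisation to methanol under weakly acidic PPTS catalysis should free the primary alcohol under conditions too mild to open the 2-alkylfuran.

**Step 5**
Reactants: 7 16-(furan-2-yl)hexadecan-1-ol
Product: 8 16-(furan-2-yl)hexadecanal
Conditions: Dess–Martin periodinane (1.3 equiv), NaHCO3 (5 equiv), CH2Cl2, 0 °C → rt
Reagents that add atoms: none
Why: The Dess–Martin oxidation stops at the aldehyde and runs at a temperature where the waxy alcohol stays dissolved, and solid NaHCO3 takes up the liberated acetic acid so that the furan meets no acid.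

**Step 6**
Reactants: 9 hex-5-yn-1-ol
Product: 10 tert-butyl(hex-5-yn-1-yloxy)dimethylsilane
Conditions: TBSCl (1.1 equiv), imidazole (2 equiv), CH2Cl2, 0 °C → rt
Reagents that add atoms: tert-butyldimethylsilyl chloride, CC(C)(C)[Si](C)(C)Cl
Why: Imidazole-promoted silylation of the primary alcohol gives an ether that should withstand the two organolithium steps ahead and leave later with fluoride.

**Step 7**
Reactants: 10 tert-butyl(hex-5-yn-1-yloxy)dimethylsilane; 8 16-(furan-2-yl)hexadecanal
Product: 12 (±)-1-[(tert-butyldimethylsilyl)oxy]-22-(furan-2-yl)docos-5-yn-7-ol, via lithium acetylide 11 (not isolated)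
Conditions: 10 (1.2 equiv), n-BuLi (1.1 equiv), THF, −78 °C; then 8 in THF, −78 → −20 °C; sat. aq. NH4Cl
Reagents that add atoms: none
Why: Deprotonation of the terminal alkyne and 1,2-addition of the lithium acetylide to the aldehyde forms the C6–C8 bond, with the alkyne kept in excess over n-BuLi so that no free base reaches the furan or the aldehyde, and the carbinol centre arises uncontrolled as a racemate that the next step erases.

**Step 8**
Reactants: 12 (±)-1-[(tert-butyldimethylsilyl)oxy]-22-(furan-2-yl)docos-5-yn-7-ol
Product: 13 1-[(tert-butyldimethylsilyl)oxy]-22-(furan-2-yl)docos-5-yn-7-one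
Conditions: activated MnO2 (20 equiv), CH2Cl2, rt
Reagents that add atoms: none
Why: Activated MnO2 oxidises the propargylically activated secondary alcohol under neutral heterogeneous conditions that should leave furan, silyl ether and the electrophilic ynone product untouched, and the only stereocentre of the route disappears.

**Step 9**
Reactants: 13 1-[(tert-butyldimethylsilyl)oxy]-22-(furan-2-yl)docos-5-yn-7-one; 14 carbon tetrabromide
Product: 16 tert-butyl{[7-(dibromomethylidene)-22-(furan-2-yl)docos-5-yn-1-yl]oxy}dimethylsilane, via dibromomethylidene(triphenyl)phosphorane 15 (not isolated)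
Conditions: 14 (2 equiv), PPh3 (4 equiv), CH2Cl2, 0 °C, 30 min; then 13, 0 °C → rt
Reagents that add atoms: carbon tetrabromide 14, BrC(Br)(Br)Br
Why: In this Ramirez dibromoolefination (a Wittig-type reaction) the non-basic ylide 15, preformed so that hardly any free phosphine meets the ynone, should add 1,2 to the sterically open, alkynyl-activated carbonyl and bring in C7, and no E/Z question arises because both bromines sit on one carbon.

**Step 10**
Reactants: 16 tert-butyl{[7-(dibromomethylidene)-22-(furan-2-yl)docos-5-yn-1-yl]oxy}dimethylsilane
Product: 18 tert-butyl{[23-(furan-2-yl)tricosa-5,7-diyn-1-yl]oxy}dimethylsilane, via bromo(lithio)alkylidene carbenoid 17 (not isolated)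
Conditions: n-BuLi (1.2 equiv), hexanes (dilute), −78 °C, then warm to −10 °C; sat. aq. NH4Cl
Reagents that add atoms: none
Why: n-BuLi exchanges one of the two geminal vinylic bromines of 16 at −78 °C, much faster than any deprotonation, and gives the α-bromo vinyllithium 17, a lithium alkylidene carbenoid centred on the CBr4-derived carbon C7. On warming, the C8 substituent lying anti to the remaining C–Br bond moves with its bonding pair to C7 while LiBr departs, so the C6–C7 bond and the C7≡C8 triple bond arise together and the cross-conjugated enyne is straightened into the linear 5,7-diyne. This is the Fritsch–Buttenberg–Wiechell rearrangement in its dibromoolefin/n-BuLi/hexanes variant, established for 1,1-dibromo-2-alkynyl olefins, an alkyl group as the second substituent on C8 being the less common case within that class. No ring is closed and no stereocentre is created, and the result does not depend on which bromine is exchanged, because a shift of the alkynyl arm or of the alkyl arm leads to the same constitution 18. The selectivity needed is exchange followed by 1,2-shift in preference to lithiation of furan C5–H, protonation of the carbenoid, 1,5-C–H insertion into the methylene chain or attack of butyl on the carbenoid. It is secured by the very fast exchange at the CBr2 group, the high migratory aptitude of the sp-carbon substituent, the non-coordinating hexane medium that keeps 17 a tight and short-lived carbenoid, and the small excess of n-BuLi (a furan lithiated by accident would simply be reprotonated on quenching).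

**Step 11**
Reactants: 18 tert-butyl{[23-(furan-2-yl)tricosa-5,7-diyn-1-yl]oxy}dimethylsilane
Product: 19 23-(furan-2-yl)tricosa-5,7-diyn-1-ol
Conditions: TBAF (1.2 equiv), THF, 0 °C → rt; H2O
Reagents that add atoms: none
Why: Fluoride-induced desilylation, driven by the strong Si–F bond, should free the primary alcohol without touching the internal diyne or the furan.

**Step 12**
Reactants: 19 23-(furan-2-yl)tricosa-5,7-diyn-1-ol
Product: 20 23-(furan-2-yl)tricosa-5,7-diynal
Conditions: Dess–Martin periodinane (1.3 equiv), NaHCO3 (5 equiv), CH2Cl2, 0 °C → rt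
Reagents that add atoms: none
Why: The buffered Dess–Martin oxidation takes the primary alcohol only as far as the aldehyde and is inert towards the diyne and the acid-sensitive furan.

**Step 13**
Reactants: 20 23-(furan-2-yl)tricosa-5,7-diynal
Product: 21 23-(furan-2-yl)tricosa-5,7-diynoic acid (target)
Conditions: NaClO2 (2 equiv), NaH2PO4 (3 equiv), 2-methyl-2-butene (30 equiv), t-BuOH/THF/H2O, 0 °C → rt
Reagents that add atoms: sodium chlorite, [Na+].[O-]Cl=O
Why: In the Pinnick oxidation chlorous acid adds to the aldehyde and fragments to the carboxylic acid, the large excess of 2-methyl-2-butene should capture the hypochlorous acid before it reaches the furan, and the phosphate buffer keeps the medium only weakly acidic.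

**Compound list**
1 | hexadecane-1,16-diol | OCCCCCCCCCCCCCCCCO | starting material
2 | 16-bromohexadecan-1-ol | OCCCCCCCCCCCCCCCCBr | intermediate
3 | 2-[(16-bromohexadecyl)oxy]tetrahydro-2H-pyran (racemic) | BrCCCCCCCCCCCCCCCCOC1CCCCO1 | intermediate
4 | furan | c1ccoc1 | starting material
5 | 2-furyllithium (formed in the flask) | [Li]c1ccco1 | intermediate
6 | 2-{[16-(furan-2-yl)hexadecyl]oxy}tetrahydro-2H-pyran (racemic) | O1CCCCC1OCCCCCCCCCCCCCCCCc1ccco1 | intermediate
7 | 16-(furan-2-yl)hexadecan-1-ol | OCCCCCCCCCCCCCCCCc1ccco1 | intermediate
8 | 16-(furan-2-yl)hexadecanal | O=CCCCCCCCCCCCCCCCc1ccco1 | intermediate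
9 | hex-5-yn-1-ol | OCCCCC#C | starting material
10 | tert-butyl(hex-5-yn-1-yloxy)dimethylsilane | C#CCCCCO[Si](C)(C)C(C)(C)C | intermediate
11 | {6-[(tert-butyldimethylsilyl)oxy]hex-1-yn-1-yl}lithium (formed in the flask) | [Li]C#CCCCCO[Si](C)(C)C(C)(C)C | intermediate
12 | 1-[(tert-butyldimethylsilyl)oxy]-22-(furan-2-yl)docos-5-yn-7-ol (racemic) | CC(C)(C)[Si](C)(C)OCCCCC#CC(O)CCCCCCCCCCCCCCCc1ccco1 | intermediate
13 | 1-[(tert-butyldimethylsilyl)oxy]-22-(furan-2-yl)docos-5-yn-7-one | CC(C)(C)[Si](C)(C)OCCCCC#CC(=O)CCCCCCCCCCCCCCCc1ccco1 | intermediate
14 | carbon tetrabromide | BrC(Br)(Br)Br | starting material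
15 | dibromomethylidene(triphenyl)phosphorane (formed in the flask) | BrC(Br)=P(c1ccccc1)(c1ccccc1)c1ccccc1 | intermediate
16 | tert-butyl{[7-(dibromomethylidene)-22-(furan-2-yl)docos-5-yn-1-yl]oxy}dimethylsilane | CC(C)(C)[Si](C)(C)OCCCCC#CC(=C(Br)Br)CCCCCCCCCCCCCCCc1ccco1 | intermediate
17 | [1-bromo-2-{6-[(tert-butyldimethylsilyl)oxy]hex-1-yn-1-yl}-17-(furan-2-yl)heptadec-1-en-1-yl]lithium (either geometry, formed in the flask) | CC(C)(C)[Si](C)(C)OCCCCC#CC(=C([Li])Br)CCCCCCCCCCCCCCCc1ccco1 | intermediate
18 | tert-butyl{[23-(furan-2-yl)tricosa-5,7-diyn-1-yl]oxy}dimethylsilane | CC(C)(C)[Si](C)(C)OCCCCC#CC#CCCCCCCCCCCCCCCCc1ccco1 | intermediate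
19 | 23-(furan-2-yl)tricosa-5,7-diyn-1-ol | OCCCCC#CC#CCCCCCCCCCCCCCCCc1ccco1 | intermediate
20 | 23-(furan-2-yl)tricosa-5,7-diynal | O=CCCCC#CC#CCCCCCCCCCCCCCCCc1ccco1 | intermediate
21 | 23-(furan-2-yl)tricosa-5,7-diynoic acid | O=C(O)CCCC#CC#CCCCCCCCCCCCCCCCc1ccco1 | target

**Step count**
- Total step count: 13.
- Longest linear sequence: 12 (steps 1–5 and 7–13, from hexadecane-1,16-diol). Step 6 is the only side-branch step.

**Steps most likely to fail**

(a) Step 10.
- What may go wrong: protonation of the carbenoid before it rearranges, insertion of the carbenoid carbon into a C–H bond of the long chain, or incomplete exchange because the waxy substrate separates from cold hexanes.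
- Fallback: a copper-catalysed Cadiot–Chodkiewicz cross-coupling replaces the rearrangement. It sets out from 8 and 10 and comes back at 18. Aldehyde 8 would be homologated with the Ohira–Bestmann reagent (K2CO3, MeOH, rt) to the terminal alkyne 2-(heptadec-16-yn-1-yl)furan F1. The furan-free alkyne 10 would be brominated (NBS, cat. AgNO3, acetone) to [(6-bromohex-5-yn-1-yl)oxy](tert-butyl)dimethylsilane F2, so that no electrophilic bromine ever meets the furan. F1 and F2 would then be joined with CuCl (cat.), NH2OH·HCl and aqueous n-BuNH2 in Et2O at 0 °C to give 18.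

(b) Step 9.
- What may go wrong: phosphine-triggered isomerisation of the ynone into conjugation, sluggish olefination of a ketone with competing enolisation, and cleavage of the silyl ether by the bromophosphonium species.
- Fallback: the dibromoolefination is moved to the aldehyde and the diyne is built by palladium catalysis. It sets out from 8 and 10 and comes back at 18. Aldehyde 8 would be treated with CBr4/PPh3 (CH2Cl2, 0 °C), where an aldehyde reacts quickly and neither ynone nor silyl ether is present, to give 2-(17,17-dibromoheptadec-16-en-1-yl)furan F3. F3 and 10 would be heated with Pd2(dba)3 (cat.), P(4-MeOC6H4)3 and Et3N in DMF at 80 °C. Zerovalent palladium should insert into the C–Br bond trans to the chain. Alkynylation then gives in the flask tert-butyl{[(7Z)-7-bromo-23-(furan-2-yl)tricos-7-en-5-yn-1-yl]oxy}dimethylsilane F4, and anti loss of HBr from it leads to 18.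

(c) Step 13.
- What may go wrong: chlorination or oxidative opening of the furan by chlorine oxidants that escape the scavenger.
- Fallback: a chlorine-free oxidative esterification through an acyl azolium, followed by saponification. It sets out from 20 and comes back at 21. Aldehyde 20 would be treated with MeOH, 1,4-dimethyl-1,2,4-triazolium iodide (cat.), DBU and MnO2 in CH2Cl2 at rt to give methyl 23-(furan-2-yl)tricosa-5,7-diynoate F5. This ester would be cleaved with LiOH in THF/H2O at rt, and gentle acidification with citric acid would give 21.

**Further compounds**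
F1 | step 10 | 2-(heptadec-16-yn-1-yl)furan | C#CCCCCCCCCCCCCCCCc1ccco1
F2 | step 10 | [(6-bromohex-5-yn-1-yl)oxy](tert-butyl)dimethylsilane | BrC#CCCCCO[Si](C)(C)C(C)(C)C
F3 | step 9 | 2-(17,17-dibromoheptadec-16-en-1-yl)furan | BrC(Br)=CCCCCCCCCCCCCCCCc1ccco1
F4 | step 9 | tert-butyl{[(7Z)-7-bromo-23-(furan-2-yl)tricos-7-en-5-yn-1-yl]oxy}dimethylsilane | CC(C)(C)[Si](C)(C)OCCCCC#C/C(Br)=C/CCCCCCCCCCCCCCCc1ccco1
F5 | step 13 | methyl 23-(furan-2-yl)tricosa-5,7-diynoate | COC(=O)CCCC#CC#CCCCCCCCCCCCCCCCc1ccco1
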